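**Retrosynthetic overview**
- Target 10 ⇐ 7: the C8 prenyl group comes from a 5-O-prenyl ether by a europium-catalysed para-Claisen–Cope shift, so the prenyl ether also masks the second ring A phenol.
- 7 ⇐ chalcone 6: the key bond is O1–C2, made by a catalytic enantioselective 6-endo oxa-Michael closure that forms ring C and sets 2S. Only one ring A phenol is free, so only one regioisomer can form.
- 6 ⇐ acetophenone 3 + isovanillin 4 (Claisen–Schmidt); 3 ⇐ symmetrical diphenol 1 + prenyl bromide 2 (mono-O-prenylation).
- Ring order: rings A and B are bought; ring C is the only ring formed (step 3).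

Assumption: 1, 2 and 4 are catalogue chemicals, and the sense of induction of the new catalyst is fixed by a first screen (it can be made from either hand of tert-leucine, and whichever catalyst delivers 2S is used).

Catalyst used in step 3 (prepared separately by the known Staudinger reaction of the tert-leucine-derived azido-thiourea with tris(4-methoxyphenyl)phosphine, not counted as a route step): the BIMP catalyst 1-[3,5-bis(trifluoromethyl)phenyl]-3-(3,3-dimethyl-1-{[tris(4-methoxyphenyl)phosphanylidene]amino}butan-2-yl)thiourea (one enantiomer; the drawing omits its configuration), SMILES CC(C)(C)C(CN=P(c1ccc(OC)cc1)(c1ccc(OC)cc1)c1ccc(OC)cc1)NC(=S)Nc1cc(C(F)(F)F)cc(C(F)(F)F)c1.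

**Route**

Step 1
Reactants: 1 1-(2,6-dihydroxy-4-methoxyphenyl)ethanone; 2 1-bromo-3-methylbut-2-ene (prenyl bromide)
Product: 3 1-[2-hydroxy-4-methoxy-6-(3-methylbut-2-enyloxy)phenyl]ethanone
Conditions: 2 (1.05 equiv), K2CO3 (1.5 equiv), acetone, reflux, 6 h
Reagents that add atoms: prenyl bromide (compound 2), CC(C)=CCBr
Why: Williamson O-alkylation of a symmetrical diphenol stops cleanly at the mono-ether because the remaining OH is locked in a hydrogen bond to the acetyl carbonyl; no stereocenter is formed.

Step 2
Reactants: 3 1-[2-hydroxy-4-methoxy-6-(3-methylbut-2-enyloxy)phenyl]ethanone; 4 3-hydroxy-4-methoxybenzaldehyde (isovanillin)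
Product: 6 (E)-3-(3-hydroxy-4-methoxyphenyl)-1-[2-hydroxy-4-methoxy-6-(3-methylbut-2-enyloxy)phenyl]prop-2-en-1-one, via aldol adduct 5 (not isolated)
Conditions: KOH (50% aq, 8 equiv), EtOH, 0 °C to rt, 36 h; then cold 1 M HCl to pH 5
Reagents that add atoms: none
Why: Claisen–Schmidt aldol condensation, in which the meta-phenoxide of isovanillin deactivates the aldehyde only weakly, E1cB dehydration of 5 gives the E-enone, and the chalcone phenoxide does not cyclise in strong base and is liberated cold.

Step 3
Reactants: 6 (E)-3-(3-hydroxy-4-methoxyphenyl)-1-[2-hydroxy-4-methoxy-6-(3-methylbut-2-enyloxy)phenyl]prop-2-en-1-one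
Product: 7 (2S)-2-(3-hydroxy-4-methoxyphenyl)-7-methoxy-5-(3-methylbut-2-enyloxy)-2,3-dihydrochromen-4-one
Conditions: BIMP catalyst defined above (10 mol %; its enantiomer chosen for 2S), toluene (0.05 M), –20 °C, 24–48 h; AcOH quench, silica plug
Reagents that add atoms: none
Why: Proposed new method: an enantioselective 6-endo-trig intramolecular oxa-Michael addition of an unactivated 2'-hydroxychalcone under bifunctional iminophosphorane catalysis. The superbasic P=N site deprotonates the chelated 2'-OH to a tight chiral aminophosphonium/phenoxide ion pair while the thiourea N–H pair binds the enone carbonyl, so the phenoxide oxygen adds to one enantiotopic face of C-β inside the catalyst pocket (this sets C2 as S) and the enolate is protonated by the P–N–H, which regenerates the base in an atom-economic isomerisation. The 6'-prenyloxy group twists the aroyl group out of conjugation, which speeds closure and makes it strongly exergonic, so the retro-oxa-Michael pathway that normally racemises flavanones should be negligible at –20 °C, and the free ring B phenol buffers the catalyst resting state. The closest known reaction types are iminophosphorane-catalysed intramolecular oxa-Michael additions of alcohols to unsaturated esters and amides, and the cinchona-thiourea-catalysed cyclisation of ester-activated 2'-hydroxychalcones; neither has been shown for plain chalcones.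

Step 4
Reactants: 7 (2S)-2-(3-hydroxy-4-methoxyphenyl)-7-methoxy-5-(3-methylbut-2-enyloxy)-2,3-dihydrochromen-4-one
Product: 10 (2S)-5-hydroxy-2-(3-hydroxy-4-methoxyphenyl)-7-methoxy-8-(3-methylbut-2-enyl)-2,3-dihydrochromen-4-one, via ortho-dienone 8 (not isolated), via para-dienone 9 (not isolated)
Conditions: Eu(fod)3 (10 mol %; the tris(heptafluoro-dimethyloctanedionate) of trivalent europium), PhCl, 80 °C, 12–24 h
Reagents that add atoms: none
Why: Europium-catalysed aromatic para-Claisen–Cope rearrangement: chelation of trivalent europium between C4=O and the 5-ether oxygen triggers the [3,3] shift to C6 (dienone 8), a second [3,3] shift carries the allyl unit to C8 as a normal prenyl group (dienone 9), and tautomerisation gives the hydrogen-bonded 5-OH phenol; C2 is not involved and stays S.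

**Compound list**

1 | 1-(2,6-dihydroxy-4-methoxyphenyl)ethanone (2',6'-dihydroxy-4'-methoxyacetophenone) | CC(=O)c1c(O)cc(OC)cc1O | starting material
2 | 1-bromo-3-methylbut-2-ene (prenyl bromide) | CC(C)=CCBr | starting material
3 | 1-[2-hydroxy-4-methoxy-6-(3-methylbut-2-enyloxy)phenyl]ethanone | CC(=O)c1c(O)cc(OC)cc1OCC=C(C)C | intermediate
4 | 3-hydroxy-4-methoxybenzaldehyde (isovanillin) | COc1ccc(C=O)cc1O | starting material
5 | 3-hydroxy-3-(3-hydroxy-4-methoxyphenyl)-1-[2-hydroxy-4-methoxy-6-(3-methylbut-2-enyloxy)phenyl]propan-1-one (racemic aldol adduct, not isolated) | COc1ccc(C(O)CC(=O)c2c(O)cc(OC)cc2OCC=C(C)C)cc1O | intermediate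
6 | (E)-3-(3-hydroxy-4-methoxyphenyl)-1-[2-hydroxy-4-methoxy-6-(3-methylbut-2-enyloxy)phenyl]prop-2-en-1-one | COc1ccc(/C=C/C(=O)c2c(O)cc(OC)cc2OCC=C(C)C)cc1O | intermediate
7 | (2S)-2-(3-hydroxy-4-methoxyphenyl)-7-methoxy-5-(3-methylbut-2-enyloxy)-2,3-dihydrochromen-4-one | COc1ccc([C@@H]2CC(=O)c3c(OCC=C(C)C)cc(OC)cc3O2)cc1O | intermediate
8 | (2S)-2-(3-hydroxy-4-methoxyphenyl)-7-methoxy-6-(2-methylbut-3-en-2-yl)-2,3-dihydro-4H-chromene-4,5(6H)-dione (ortho-dienone, C6 epimers, not isolated) | COc1ccc([C@@H]2CC(=O)C3=C(O2)C=C(OC)C(C3=O)C(C)(C)C=C)cc1O | intermediate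
9 | (2S)-2-(3-hydroxy-4-methoxyphenyl)-7-methoxy-8-(3-methylbut-2-enyl)-2,3-dihydro-4H-chromene-4,5(8H)-dione (para-dienone, C8 epimers, not isolated) | COc1ccc([C@@H]2CC(=O)C3=C(O2)C(CC=C(C)C)C(OC)=CC3=O)cc1O | intermediate
10 | (2S)-5-hydroxy-2-(3-hydroxy-4-methoxyphenyl)-7-methoxy-8-(3-methylbut-2-enyl)-2,3-dihydrochromen-4-one (CNP0228678.1) | COc1ccc([C@@H]2CC(=O)c3c(O)cc(OC)c(CC=C(C)C)c3O2)cc1O | target

**Totals**

Total step count: 4. Longest linear sequence: 4 steps (1 → 3 → 6 → 7 → 10).

**Steps most likely to fail, with fallbacks**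

Step 3 (the proposed new method). The risks are a slow closure on the electron-rich ring B enone, erosion of ee by a background cyclisation mediated by the ring B phenoxide or by reversible ring opening, and an unknown sense of induction. The ee is checked by chiral HPLC and the 2S configuration by CD (positive band near 330 nm, negative near 290 nm). The fallback uses known chemistry only, sets out from 6 and rejoins at 7. Chalcone 6 is heated with NaOAc in EtOH at reflux, the standard base-mediated chalcone–flavanone isomerisation, to give racemic 2-(3-hydroxy-4-methoxyphenyl)-7-methoxy-5-(3-methylbut-2-enyloxy)-2,3-dihydrochromen-4-one F1. The racemate is separated by preparative chiral chromatography on an amylose tris(3,5-dimethylphenylcarbamate) phase. The (2S)-enantiomer is 7; the (2R)-enantiomer F2 is re-racemised under the same NaOAc conditions and recycled.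

Step 4. The risks are that the rearrangement stops at the ortho stage (the 6-(2-methylbut-3-en-2-yl) phenol from tautomerisation of 8) and that Lewis-acid ring opening of the 5-hydroxyflavanone partly erodes C2. The fallback installs the prenyl group before ring C exists; it sets out from 3 and rejoins at 10. Ether 3 is heated in N,N-diethylaniline at 200 °C (thermal para-Claisen–Cope of an ortho-acyl aryl prenyl ether) to give 1-[2,6-dihydroxy-4-methoxy-3-(3-methylbut-2-enyl)phenyl]ethanone F3. The unhindered, non-chelated phenol remote from the prenyl group is masked with MOMCl and iPr2NEt in CH2Cl2 at 0 °C to give 1-[2-hydroxy-4-methoxy-6-(methoxymethoxy)-3-(3-methylbut-2-enyl)phenyl]ethanone F4. Claisen–Schmidt condensation with 4 (KOH, EtOH) gives (E)-3-(3-hydroxy-4-methoxyphenyl)-1-[2-hydroxy-4-methoxy-6-(methoxymethoxy)-3-(3-methylbut-2-enyl)phenyl]prop-2-en-1-one F5. The only free ring A phenol is now the one next to the prenyl group, so closure by the step 3 catalysis (catalyst of the appropriate hand) gives (2S)-2-(3-hydroxy-4-methoxyphenyl)-7-methoxy-5-(methoxymethoxy)-8-(3-methylbut-2-enyl)-2,3-dihydrochromen-4-one F6. Removal of the MOM group with 3 M HCl in MeOH at rt gives 10.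

Step 2. The risks are a sluggish condensation of the isovanillin phenoxide and partial racemic ring closure to flavanone during acidification. The fallback masks the aldehyde phenol; it sets out from 4 (coupled with 3) and rejoins at 6. Isovanillin 4 is treated with 3,4-dihydro-2H-pyran and PPTS in CH2Cl2 to give 4-methoxy-3-(oxan-2-yloxy)benzaldehyde F7. Claisen–Schmidt condensation with 3 (KOH, EtOH, rt) gives (E)-1-[2-hydroxy-4-methoxy-6-(3-methylbut-2-enyloxy)phenyl]-3-[4-methoxy-3-(oxan-2-yloxy)phenyl]prop-2-en-1-one F8. Mild acetal exchange with PPTS in MeOH at rt releases 6 without touching the prenyl ether.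

**Further compounds**

F1 | step 3 | racemic 2-(3-hydroxy-4-methoxyphenyl)-7-methoxy-5-(3-methylbut-2-enyloxy)-2,3-dihydrochromen-4-one | COc1ccc(C2CC(=O)c3c(OCC=C(C)C)cc(OC)cc3O2)cc1O
F2 | step 3 | (2R)-2-(3-hydroxy-4-methoxyphenyl)-7-methoxy-5-(3-methylbut-2-enyloxy)-2,3-dihydrochromen-4-one | COc1ccc([C@H]2CC(=O)c3c(OCC=C(C)C)cc(OC)cc3O2)cc1O
F3 | step 4 | 1-[2,6-dihydroxy-4-methoxy-3-(3-methylbut-2-enyl)phenyl]ethanone | CC(=O)c1c(O)cc(OC)c(CC=C(C)C)c1O
F4 | step 4 | 1-[2-hydroxy-4-methoxy-6-(methoxymethoxy)-3-(3-methylbut-2-enyl)phenyl]ethanone | CC(=O)c1c(OCOC)cc(OC)c(CC=C(C)C)c1O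
F5 | step 4 | (E)-3-(3-hydroxy-4-methoxyphenyl)-1-[2-hydroxy-4-methoxy-6-(methoxymethoxy)-3-(3-methylbut-2-enyl)phenyl]prop-2-en-1-one | COc1ccc(/C=C/C(=O)c2c(OCOC)cc(OC)c(CC=C(C)C)c2O)cc1O
F6 | step 4 | (2S)-2-(3-hydroxy-4-methoxyphenyl)-7-methoxy-5-(methoxymethoxy)-8-(3-methylbut-2-enyl)-2,3-dihydrochromen-4-one | COc1ccc([C@@H]2CC(=O)c3c(OCOC)cc(OC)c(CC=C(C)C)c3O2)cc1O
F7 | step 2 | 4-methoxy-3-(oxan-2-yloxy)benzaldehyde (racemic acetal) | COc1ccc(C=O)cc1OC1CCCCO1
F8 | step 2 | (E)-1-[2-hydroxy-4-methoxy-6-(3-methylbut-2-enyloxy)phenyl]-3-[4-methoxy-3-(oxan-2-yloxy)phenyl]prop-2-en-1-one (racemic acetal) | COc1ccc(/C=C/C(=O)c2c(O)cc(OC)cc2OCC=C(C)C)cc1OC1CCCCO1
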